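**Strategy.** The dihydrofuran ring (O1–C2–C3–C3a–C7a) is closed last by moving the benzylic carbon C2 from carbon (C7) to oxygen (O1). C7 of the cyclohexenone ring is the central carbon, and O1 the enol oxygen, of a masked 1,3-dione, and C2 is benzylic to the trimethoxyphenyl ring. The target is therefore the O-alkylated isomer of a bicyclo[3.2.1]octane-2,8-dione in which C2 is bonded to C7. That bridged dione is made by an enantioselective titanium-promoted [5+2] union of an allylmethoxybenzoquinone with (Z)-isoelemicin. Acid then ionises the C7–C2 bond, O1 captures the cation, and C2 and C5 settle into their stable configurations.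

Key step: step 8

Numbering: the target and 12–14 carry benzofuran numbering (O1, C2, C3, C3a, C4–C7, C7a). Compounds 9–11 carry bicyclo[3.2.1]octane numbering; their C1, C2, C3, C4, C5, C6, C7, C8 become C7, C6, C5, C4, C3a, C3, C2, C7a of the target.

Assumption: the TADDOLate is taken to shield one quinone face, with the face chosen by the TADDOL enantiomer.

Step 1
Reactants: 1 3,4-dimethoxyphenol; 2 allyl bromide (3-bromoprop-1-ene)
Product: 3 4-(allyloxy)-1,2-dimethoxybenzene
Conditions: K2CO3, acetone, reflux
Reagents that add atoms: none
Why: Williamson ether synthesis: the phenoxide of 1 displaces bromide from the allylic halide (SN2), and no stereocenter is formed.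

Step 2
Reactants: 3 4-(allyloxy)-1,2-dimethoxybenzene
Product: 4 2-allyl-4,5-dimethoxyphenol
Conditions: N,N-diethylaniline, 190 °C
Reagents that add atoms: none
Why: Aromatic Claisen rearrangement ([3,3]-sigmatropic shift followed by tautomerisation) should move the allyl group to the open ortho position C6 rather than to the hindered C2 between the two oxygen substituents.

Step 3
Reactants: 4 2-allyl-4,5-dimethoxyphenol
Product: 5 2-allyl-5-methoxy-1,4-benzoquinone
Conditions: PhI(OAc)2, MeCN/H2O, 0 °C
Reagents that add atoms: water, O
Why: Oxidative demethylation of a para-methoxyphenol with a trivalent iodine reagent: water adds to the methoxy-bearing para carbon of the activated phenol and the hemiketal loses methanol to give the para-quinone, the allyl group being inert.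

Step 4
Reactants: 6 5-bromo-1,2,3-trimethoxybenzene; 7 (Z)-prop-1-en-1-ylboronic acid
Product: 8 (Z)-1,2,3-trimethoxy-5-(prop-1-en-1-yl)benzene ((Z)-isoelemicin)
Conditions: Pd(PPh3)4 (cat.), K2CO3, 1,4-dioxane/H2O, 80 °C
Reagents that add atoms: none
Why: Suzuki–Miyaura coupling with zerovalent palladium transfers the alkenyl group with retention of configuration, so the Z geometry of 7 should be carried into 8.

Step 5
Reactants: 5 2-allyl-5-methoxy-1,4-benzoquinone; 8 (Z)-isoelemicin
Product: 9 (1S,5S,6R,7S)-3-hydroxy-6-methyl-5-(prop-2-en-1-yl)-7-(3,4,5-trimethoxyphenyl)bicyclo[3.2.1]oct-3-ene-2,8-dione (methyl and aryl both endo, on the side of the C2–C4 bridge)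
Conditions: TADDOL (1.1 equiv, enantiomer chosen to give 9), TiCl4 and Ti(OiPr)4 (0.55 equiv each), CH2Cl2, −78 °C; 8, −78 to −20 °C; then H2O
Reagents that add atoms: none
Why: Quinone–alkene [5+2] cycloaddition promoted by a chiral tetravalent titanium TADDOLate: titanium chelated by the C4 carbonyl and the C5 methoxy oxygen of 5 makes the allyl-bearing C2 the electrophilic β-carbon, the Z alkene bonds there with its methyl-bearing carbon and to C6 with its benzylic carbon on one face (suprafacial, geometry retained) with the aryl ring stacked over the quinone (endo), which places methyl and aryl on the side of the C2–C4 bridge and fixes C6 relative to C5 in 9, the TADDOLate shields one quinone face and so sets the absolute configuration, and chloride removes the methyl group from the oxocarbenium ion left at the former quinone C5.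

Step 6
Reactants: 9 the hydroxy enedione of step 5
Product: 10 (1S,5S,6R,7S)-3-methoxy-6-methyl-5-(prop-2-en-1-yl)-7-(3,4,5-trimethoxyphenyl)bicyclo[3.2.1]oct-3-ene-2,8-dione
Conditions: Me2SO4, K2CO3, acetone, 23 °C
Reagents that add atoms: dimethyl sulfate, COS(=O)(=O)OC
Why: O-Alkylation of the acidic diosphenol (enol of a 1,2-diketone) with a hard methylating agent should occur on oxygen; the stereocenters are not involved.

Step 7
Reactants: 10 the methoxy enedione of step 6
Product: 11 (1S,5R,6R,7S)-3-methoxy-6-methyl-5-(prop-2-en-1-yl)-7-(3,4,5-trimethoxyphenyl)bicyclo[3.2.1]octane-2,8-dione, both C3 epimers (same spatial arrangement at C5 as in 10; only the descriptor changes)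
Conditions: [(Ph3P)CuH]6 (0.4 equiv), H2O (3 equiv), THF, 23 °C
Reagents that add atoms: none
Why: Copper hydride conjugate reduction: hydride adds to C4 of the α-methoxy enone and the copper enolate is protonated by water at C3 without control (either C3 epimer serves in step 8), while this reagent should leave the isolated C8 ketone and the terminal alkene untouched.

Step 8
Reactants: 11 the saturated bridged dione of step 7
Product: 14 (2S,3S,3aR,5R)-5-methoxy-3-methyl-3a-(prop-2-en-1-yl)-2-(3,4,5-trimethoxyphenyl)-3,3a,4,5-tetrahydro-1-benzofuran-6(2H)-one, via 2,3-cis isomer 12 (not isolated), via C5 epimer 13 (not isolated)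
Conditions: TfOH (10 mol %), CH2Cl2, −40 to 0 °C; then DBU (30 mol %), 23 °C
Reagents that add atoms: none
Why: Protonation of the non-enolisable bridged β-diketone at a carbonyl oxygen triggers a Grob-type retro-alkylation in which the C1–C7 bond of 11 (C7–C2 of the target), which lies axial to the C2 carbonyl π system, ionises to a 1,3-dione enol and a benzylic cation stabilised by the trimethoxyphenyl ring; the enol oxygen on C8 (the future O1) then captures the cation in a 5-exo-tet, SN1-type closure that forms the O1–C2 bond and with it the dihydrofuran ring, the other enol oxygen being placed only for a seven-membered ring. The closest known reaction type is the acid-induced rearrangement of bicyclo[3.2.1]octanoid neolignans into hydrobenzofuranoid neolignans. C2 is the one stereocenter made here and is under thermodynamic control: the vinylogous-ester oxygen is a good leaving group, so the kinetically formed 2,3-cis isomer 12 should re-ionise until the aryl group sits trans to the C3 methyl group. C3 and C3a are untouched and keep the configuration set in step 5, provided the cation is captured faster than it loses the C3 proton or meets the allyl double bond, which the neighbouring enol oxygen and the low temperature should secure. DBU then epimerises the enolisable C5 to the isomer with an equatorial methoxy group anti to the pseudoaxial allyl group (13 to 14). The driving force is the release of bridge strain and the gain of a conjugated vinylogous ester from a β-diketone that cannot enolise.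

**Compound list**

1 | 3,4-dimethoxyphenol | COc1ccc(O)cc1OC | starting material
2 | allyl bromide (3-bromoprop-1-ene) | C=CCBr | starting material
3 | 4-(allyloxy)-1,2-dimethoxybenzene | C=CCOc1ccc(OC)c(OC)c1 | intermediate
4 | 2-allyl-4,5-dimethoxyphenol | C=CCc1cc(OC)c(OC)cc1O | intermediate
5 | 2-allyl-5-methoxy-1,4-benzoquinone | C=CCC1=CC(=O)C(OC)=CC1=O | intermediate
6 | 5-bromo-1,2,3-trimethoxybenzene | COc1cc(Br)cc(OC)c1OC | starting material
7 | (Z)-prop-1-en-1-ylboronic acid | C/C=C\B(O)O | starting material
8 | (Z)-1,2,3-trimethoxy-5-(prop-1-en-1-yl)benzene | C/C=C\c1cc(OC)c(OC)c(OC)c1 | intermediate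
9 | (1S,5S,6R,7S)-3-hydroxy-6-methyl-5-(prop-2-en-1-yl)-7-(3,4,5-trimethoxyphenyl)bicyclo[3.2.1]oct-3-ene-2,8-dione | C=CC[C@]12C=C(O)C(=O)[C@H](C1=O)[C@@H](c1cc(OC)c(OC)c(OC)c1)[C@H]2C | intermediate
10 | (1S,5S,6R,7S)-3-methoxy-6-methyl-5-(prop-2-en-1-yl)-7-(3,4,5-trimethoxyphenyl)bicyclo[3.2.1]oct-3-ene-2,8-dione | C=CC[C@]12C=C(OC)C(=O)[C@H](C1=O)[C@@H](c1cc(OC)c(OC)c(OC)c1)[C@H]2C | intermediate
11 | (1S,5R,6R,7S)-3-methoxy-6-methyl-5-(prop-2-en-1-yl)-7-(3,4,5-trimethoxyphenyl)bicyclo[3.2.1]octane-2,8-dione, both C3 epimers | C=CC[C@]12CC(OC)C(=O)[C@H](C1=O)[C@@H](c1cc(OC)c(OC)c(OC)c1)[C@H]2C | intermediate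
12 | (2R,3S,3aR)-5-methoxy-3-methyl-3a-(prop-2-en-1-yl)-2-(3,4,5-trimethoxyphenyl)-3,3a,4,5-tetrahydro-1-benzofuran-6(2H)-one, 2,3-cis isomer, both C5 epimers | C=CC[C@]12CC(OC)C(=O)C=C1O[C@@H](c1cc(OC)c(OC)c(OC)c1)[C@H]2C | intermediate
13 | (2S,3S,3aR,5S)-5-methoxy-3-methyl-3a-(prop-2-en-1-yl)-2-(3,4,5-trimethoxyphenyl)-3,3a,4,5-tetrahydro-1-benzofuran-6(2H)-one, C5 epimer of the target | C=CC[C@]12C[C@H](OC)C(=O)C=C1O[C@H](c1cc(OC)c(OC)c(OC)c1)[C@H]2C | intermediate
14 | (2S,3S,3aR,5R)-5-methoxy-3-methyl-3a-(prop-2-en-1-yl)-2-(3,4,5-trimethoxyphenyl)-3,3a,4,5-tetrahydro-1-benzofuran-6(2H)-one | C=CC[C@]12C[C@@H](OC)C(=O)C=C1O[C@H](c1cc(OC)c(OC)c(OC)c1)[C@H]2C | target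

**Step count.** Total: 8 steps. Longest linear sequence: 7 steps (1 → 3 → 4 → 5 → 9 → 10 → 11 → 14); step 4 is a one-step side branch.

**Steps most likely to fail**

Step 5. The titanium TADDOLate may discriminate poorly between the two quinone faces at the substituted carbon. The Z alkene may also react sluggishly and lose its endo preference, so both facial and endo selectivity are at risk. The fallback sets out from 4 and gives up asymmetric induction for a racemic union and a resolution. Oxidation of 4 with PhI(OAc)2 in methanol gives the quinone monoketal 2-allyl-4,4,5-trimethoxycyclohexa-2,5-dien-1-one F1. Ionisation of F1 with SnCl4 in CH2Cl2 at −30 °C in the presence of 8 is a cation–alkene [5+2] cycloaddition of the methoxy-stabilised cyclohexadienyl cation. After aqueous work-up it should give the methyl ether directly as a racemate, that is 10 together with its mirror image (1R,5R,6S,7R)-3-methoxy-6-methyl-5-(prop-2-en-1-yl)-7-(3,4,5-trimethoxyphenyl)bicyclo[3.2.1]oct-3-ene-2,8-dione F2. The two are separated by preparative chromatography on a chiral stationary phase, and the route is rejoined at 10.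

Step 8. The benzylic cation may lose the C3 proton (styrene formation, then scrambling of C3 on re-protonation) or be captured by the allyl double bond before O1 closes. Ionisation of the saturated dione may also need acid strong enough to open these paths. The fallback sets out from 10 and carries out the carbon-to-oxygen shift before the reduction. In this unsaturated series the departing enol is a more acidic, cross-conjugated hydroxydienone, so TsOH in benzene at 23 °C should suffice. After equilibration at C2 this should give the dienone (2S,3S,3aS)-5-methoxy-3-methyl-3a-(prop-2-en-1-yl)-2-(3,4,5-trimethoxyphenyl)-3,3a-dihydro-1-benzofuran-6(2H)-one F4. Conjugate reduction of its methoxy-bearing C4=C5 bond with [(Ph3P)CuH]6 in wet THF (the C7=C7a bond is a deactivated vinylogous ester), followed by DBU equilibration at C5, returns to the route at 14.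

Step 7. Hydride transfer to the neopentylic C4 of the α-methoxy enone may be slow, so that 1,2-addition of hydride to the strained bridging C8 ketone competes (over-reduction). The fallback sets out from 10 and accepts reduction at both sites. Excess K[s-Bu3BH] in THF at −78 °C should add hydride 1,4 to the enone and 1,2 to C8. This gives (1S,5R,6R,7S)-8-hydroxy-3-methoxy-6-methyl-5-(prop-2-en-1-yl)-7-(3,4,5-trimethoxyphenyl)bicyclo[3.2.1]octan-2-one F3 as a mixture of C3 and C8 epimers. Re-oxidation of the C8 carbinol with Dess–Martin periodinane in CH2Cl2 returns to the route at 11.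

Further compounds
F1 | step 5 | 2-allyl-4,4,5-trimethoxycyclohexa-2,5-dien-1-one | C=CCC1=CC(OC)(OC)C(OC)=CC1=O
F2 | step 5 | (1R,5R,6S,7R)-3-methoxy-6-methyl-5-(prop-2-en-1-yl)-7-(3,4,5-trimethoxyphenyl)bicyclo[3.2.1]oct-3-ene-2,8-dione (enantiomer of 10) | C=CC[C@@]12C=C(OC)C(=O)[C@@H](C1=O)[C@H](c1cc(OC)c(OC)c(OC)c1)[C@@H]2C
F3 | step 7 | (1S,5R,6R,7S)-8-hydroxy-3-methoxy-6-methyl-5-(prop-2-en-1-yl)-7-(3,4,5-trimethoxyphenyl)bicyclo[3.2.1]octan-2-one, C3 and C8 epimers | C=CC[C@]12CC(OC)C(=O)[C@H](C1O)[C@@H](c1cc(OC)c(OC)c(OC)c1)[C@H]2C
F4 | step 8 | (2S,3S,3aS)-5-methoxy-3-methyl-3a-(prop-2-en-1-yl)-2-(3,4,5-trimethoxyphenyl)-3,3a-dihydro-1-benzofuran-6(2H)-one | C=CC[C@]12C=C(OC)C(=O)C=C1O[C@H](c1cc(OC)c(OC)c(OC)c1)[C@H]2C
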